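**Plan**
- Retrosynthesis: cut C3–CH2CO2H and C6–C7 (both at peroxy-acetal carbons), then take O1–O2 out from between C3 and C6. This leaves (S)-1,3-diethylcyclobutene, a ketene silyl acetal and a C12 vinylsilane.
- Enabling feature: O1–O2 is flanked by C6 and C3, which are also joined through C5–C4, so the 1,2-dioxane is the O–O insertion product of the cyclobutene C3=C6 bond. On the chair fixed by the cis C4/C6 ethyl groups, the C6 alkenyl and C3 acetate arms are both axial, as expected from axial capture of cyclic peroxycarbenium ions.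
- Forward: but-1-ene + dichloroketene → 3-ethylcyclobutanone → (S)-1,3-diethylcyclobutene; ozonolysis in methanol expands the four-membered ring to a 3,6-dimethoxy-1,2-dioxane; then C6 alkenylation, C3 carboxymethylation, saponification.
- Side chain (5 steps): Et2Zn addition to (E)-pent-2-enal, Johnson–Claisen, DIBAL/Ohira–Bestmann, ethylcupration/iodination, silylation.
- Stereochemistry: C4 from enantioselective deprotonation (step 3); C6 and C3 by substrate control from C4 (steps 12, 13); C10 from ligand-controlled Et2Zn addition and Claisen chirality transfer (steps 7, 8); 11E from the Claisen chair, 7E from syn-carbocupration and retentive ipso-substitution.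

Key step: step 6

Remark: the absolute sense of the two reagent-controlled steps (3 and 7) is assigned by analogy with benzaldehyde and 4-substituted cyclohexanones; should a first run show the opposite sense, the enantiomeric amide or ligand is used and nothing else changes.

**Step 1**
Reactants: 1 but-1-ene; 2 trichloroacetyl chloride
Product: 4 2,2-dichloro-3-ethylcyclobutan-1-one (racemic), via dichloroketene 3 (not isolated)
Conditions: Zn–Cu couple, POCl3, Et2O, excess condensed but-1-ene, 0 °C → rt (dry-ice condenser)
Reagents that add atoms: none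
Why: Zinc dechlorinates 2 to dichloroketene, which undergoes the thermal ketene–alkene [2+2] cycloaddition with the terminal CH2 of 1 bonding to the ketene carbonyl carbon, so the ethyl group ends up at C3; the racemic stereocenter is erased in step 2.

**Step 2**
Reactants: 4 2,2-dichloro-3-ethylcyclobutan-1-one
Product: 5 3-ethylcyclobutan-1-one
Conditions: Zn dust, AcOH, rt → 50 °C
Reagents that add atoms: none
Why: Reductive dehalogenation of the α,α-dichloro ketone with zinc in acetic acid should give achiral 5, whose two α-methylene groups are enantiotopic.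

**Step 3**
Reactants: 5 3-ethylcyclobutan-1-one
Product: 6 (S)-(3-ethylcyclobut-1-en-1-yl)oxytrimethylsilane
Conditions: lithium (R,R)-bis(1-phenylethyl)amide (from the amine and n-BuLi), TMSCl (internal quench), THF, −100 °C
Reagents that add atoms: chlorotrimethylsilane, C[Si](C)(C)Cl
Why: Enantioselective deprotonation with a chiral lithium amide (Koga–Simpkins desymmetrisation, precedented for 3-substituted cyclobutanones) removes one of the enantiotopic α-CH2 groups and internal silylation traps the enolate; this fixes the stereocenter that becomes C4 of the target (S).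

**Step 4**
Reactants: 6 (S)-(3-ethylcyclobut-1-en-1-yl)oxytrimethylsilane
Product: 8 (S)-3-ethylcyclobut-1-en-1-yl trifluoromethanesulfonate, via lithium enolate 7 (not isolated)
Conditions: MeLi, THF, 0 °C; then PhNTf2, −78 °C → rt; aqueous work-up
Reagents that add atoms: N-phenylbis(trifluoromethanesulfonimide), O=S(=O)(N(c1ccccc1)S(=O)(=O)C(F)(F)F)C(F)(F)F
Why: Methyllithium cleaves the O–Si bond to the regiodefined lithium enolate (Stork), which is O-sulfonylated; the stereocenter is not involved.

**Step 5**
Reactants: 8 (S)-3-ethylcyclobut-1-en-1-yl trifluoromethanesulfonate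
Product: 9 (S)-1,3-diethylcyclobut-1-ene
Conditions: EtMgBr, Fe(acac)3 (5 mol%), THF/NMP, −30 °C; product kept as a CH2Cl2 solution
Reagents that add atoms: ethylmagnesium bromide, CC[Mg]Br
Why: Iron-catalysed alkyl–alkenyl cross-coupling of an enol triflate with a Grignard reagent (Kochi–Fürstner type) should replace OTf by ethyl without touching the allylic stereocenter.

**Step 6**
Reactants: 9 (S)-1,3-diethylcyclobut-1-ene
Product: 14 (4S)-4,6-diethyl-3,6-dimethoxy-1,2-dioxane (C3/C6 epimer mixture), via primary ozonide 10 (not isolated), via carbonyl oxide 11 (not isolated), via methoxy hydroperoxide 12 (not isolated), via peroxy hemiacetal 13 (not isolated)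
Conditions: O3, CH2Cl2–MeOH (3:1), −78 °C; N2 purge; then HC(OMe)3, TsOH·H2O (5 mol%), −20 °C → rt; peroxides handled only in solution
Reagents that add atoms: ozone, [O-][O+]=O; methanol, CO; trimethyl orthoformate, COC(OC)OC
Why: Ozone adds to the only C=C by 1,3-dipolar cycloaddition to give primary ozonide 10, whose cycloreversion gives the tethered carbonyl oxide/aldehyde 11; methanol captures the carbonyl oxide as α-methoxy hydroperoxide 12 and its OOH group adds to the aldehyde four atoms away, so that O–O ends up inserted into the former C=C bond of the four-membered ring (net 4 → 6 oxidative ring expansion). The closest known reaction type is the Criegee ozonolysis of cycloalkenes in methanol, in which the α-methoxy hydroperoxide closes on the second carbonyl group to a cyclic peroxy hemiacetal two atoms larger than the alkene ring; acid and orthoformate then convert hemiacetal 13 into bis-ketal 14. Ring closures: the transient 1,2,3-trioxolane by concerted [3+2] cycloaddition, the 1,2-dioxane by 6-exo-trig addition of the hydroperoxide oxygen to the C3 carbonyl. No stereocenter of the target is set here: C3 and C6 are formed as equilibrating peroxy-acetal centers (anomeric control, a mixture is tolerated because both are ionised later) and C4 is not touched. The step needs methanol capture and six-membered closure in preference to oligomeric peroxides; the 1,4-relationship of the two carbonyl carbons, the excess of methanol and the low temperature should secure this, and either sense of cycloreversion converges on 14 after the acetal exchange.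

**Step 7**
Reactants: 15 (E)-pent-2-enal
Product: 16 (R,E)-hept-4-en-3-ol
Conditions: Et2Zn, (+)-3-exo-morpholinoisoborneol [(+)-MIB, 4 mol%], hexanes/toluene, 0 °C; 1 M HCl work-up
Reagents that add atoms: diethylzinc, CC[Zn]CC
Why: Catalytic enantioselective 1,2-addition of diethylzinc to an enal with an amino-alcohol ligand (Noyori/Nugent type) should set the carbinol center (R) under ligand control; it becomes C10 by chirality transfer.

**Step 8**
Reactants: 16 (R,E)-hept-4-en-3-ol
Product: 18 ethyl (R,E)-3-ethylhept-4-enoate, via mixed ketene acetal 17 (not isolated)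
Conditions: MeC(OEt)3 (5 equiv), EtCO2H (cat.), 138 °C, EtOH distilled off
Reagents that add atoms: triethyl orthoacetate, CCOC(C)(OCC)OCC
Why: Johnson–Claisen rearrangement through a chair transition state with the carbinol ethyl group equatorial transfers the C–O chirality suprafacially to the new C–C bond (R at the future C10) and gives the E alkene (C11=C12).

**Step 9**
Reactants: 18 ethyl (R,E)-3-ethylhept-4-enoate
Product: 20 (R,E)-4-ethyloct-5-en-1-yne, via aldehyde 19 (not isolated)
Conditions: DIBAL-H (1.05 equiv), CH2Cl2, −78 °C; then MeOH, K2CO3, Ohira–Bestmann reagent, −78 °C → rt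
Reagents that add atoms: dimethyl (1-diazo-2-oxopropyl)phosphonate, COP(=O)(OC)C(=[N+]=[N-])C(C)=O
Why: DIBAL-H stops at the aldehyde level at −78 °C and the Seyferth–Gilbert homologation (Ohira–Bestmann) converts the aldehyde in the same pot into the terminal alkyne; the β-stereocenter cannot epimerise.

**Step 10**
Reactants: 20 (R,E)-4-ethyloct-5-en-1-yne
Product: 22 (1E,4R,5E)-2,4-diethyl-1-iodoocta-1,5-diene, via alkenylcopper 21 (not isolated)
Conditions: EtMgBr, CuBr·SMe2, Et2O/Me2S, −45 → −25 °C; then I2, THF, −78 → 0 °C
Reagents that add atoms: ethylmagnesium bromide, CC[Mg]Br; iodine, II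
Why: Normant syn-carbocupration of a terminal alkyne places ethyl on the internal and copper on the terminal carbon, and iodinolysis with retention should give the (E)-iodide with iodine trans to the chain.

**Step 11**
Reactants: 22 (1E,4R,5E)-2,4-diethyl-1-iodoocta-1,5-diene
Product: 24 [(1E,4R,5E)-2,4-diethylocta-1,5-dien-1-yl]trimethylsilane, via alkenyllithium 23 (not isolated)
Conditions: t-BuLi (2.1 equiv), Et2O, −78 °C; then TMSCl, −78 °C → rt
Reagents that add atoms: chlorotrimethylsilane, C[Si](C)(C)Cl
Why: Iodine–lithium exchange and silylation both proceed with retention of alkene geometry, giving the (E)-vinylsilane.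

**Step 12**
Reactants: 14 (4S)-4,6-diethyl-3,6-dimethoxy-1,2-dioxane; 24 [(1E,4R,5E)-2,4-diethylocta-1,5-dien-1-yl]trimethylsilane
Product: 27 (4S,6R)-4,6-diethyl-6-[(1E,4R,5E)-2,4-diethylocta-1,5-dien-1-yl]-3-methoxy-1,2-dioxane (C3 epimer mixture), via peroxycarbenium ion 25 (not isolated), via β-silyl cation 26 (not isolated)
Conditions: TMSOTf (0.3 equiv), 2,6-di-tert-butyl-4-methylpyridine (0.4 equiv), CH2Cl2, −78 °C; Et3N then NaHCO3 quench at −78 °C
Reagents that add atoms: none
Why: Proposed new method: the silyl triflate should ionise the tertiary C6 methoxy group (ketal much faster than the C3 acetal) to peroxycarbenium ion 25, the 2,2-dialkyl vinylsilane should attack it at its silicon-bearing carbon to give the tertiary β-silyl cation 26, and loss of Me3Si+ regenerates the promoter and the alkene with retention of geometry (ipso SE2 substitution); the closest known reactions are the Lewis acid-mediated Sakurai-type substitutions of 3-alkoxy-1,2-dioxolanes and -dioxanes with allylsilanes via peroxycarbenium ions and the ipso substitution of vinylsilanes by oxocarbenium ions; the C6 stereocenter (R) should follow from axial attack on the half-chair with the C4 ethyl group pseudo-equatorial, that is anti to the C4 ethyl group.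

**Step 13**
Reactants: 27 (4S,6R)-4,6-diethyl-6-[(1E,4R,5E)-2,4-diethylocta-1,5-dien-1-yl]-3-methoxy-1,2-dioxane
Product: 29 methyl 2-[(3S,4S,6R)-4,6-diethyl-6-[(1E,4R,5E)-2,4-diethylocta-1,5-dien-1-yl]-1,2-dioxan-3-yl]acetate, via peroxycarbenium ion 28 (not isolated)
Conditions: 1-(tert-butyldimethylsilyloxy)-1-methoxyethene (3 equiv), TMSOTf (0.3 equiv), 2,6-di-tert-butyl-4-methylpyridine, CH2Cl2, −78 → −45 °C
Reagents that add atoms: 1-(tert-butyldimethylsilyloxy)-1-methoxyethene, C=C(OC)O[Si](C)(C)C(C)(C)C
Why: Lewis acid-mediated substitution of a cyclic peroxy acetal by a silyl ketene acetal via a peroxycarbenium ion (Mukaiyama type, as used for 3-alkoxy-1,2-dioxolanes); the cis C4/C6 ethyl groups lock the half-chair so that axial attack should place the acetate arm cis to the C4 ethyl group (3S).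

**Step 14**
Reactants: 29 methyl 2-[(3S,4S,6R)-4,6-diethyl-6-[(1E,4R,5E)-2,4-diethylocta-1,5-dien-1-yl]-1,2-dioxan-3-yl]acetate
Product: 30 plakortide N
Conditions: LiOH·H2O, THF/MeOH/H2O, 0 °C → rt; then 1 M HCl to pH 4 at 0 °C
Reagents that add atoms: lithium hydroxide, [Li+].[OH-]
Why: Saponification of the methyl ester under mild conditions should leave the dialkyl peroxide and all stereocenters untouched, since hydroxide attack at the ester carbonyl is faster than α-deprotonation.

**Compound list**
1 | but-1-ene | C=CCC | starting material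
2 | trichloroacetyl chloride | ClC(Cl)(Cl)C(Cl)=O | starting material
3 | dichloroketene | ClC(Cl)=C=O | intermediate
4 | 2,2-dichloro-3-ethylcyclobutan-1-one (racemic) | CCC1CC(=O)C1(Cl)Cl | intermediate
5 | 3-ethylcyclobutan-1-one | CCC1CC(=O)C1 | intermediate
6 | (S)-(3-ethylcyclobut-1-en-1-yl)oxytrimethylsilane | C[Si](C)(C)OC1=C[C@@H](CC)C1 | intermediate
7 | lithium (S)-3-ethylcyclobut-1-en-1-olate | [Li]OC1=C[C@@H](CC)C1 | intermediate
8 | (S)-3-ethylcyclobut-1-en-1-yl trifluoromethanesulfonate | FC(F)(F)S(=O)(=O)OC1=C[C@@H](CC)C1 | intermediate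
9 | (S)-1,3-diethylcyclobut-1-ene | CCC1=C[C@@H](CC)C1 | intermediate
10 | (6S)-1,6-diethyl-2,3,4-trioxabicyclo[3.2.0]heptane (primary ozonide) | CCC12OOOC1[C@@H](CC)C2 | intermediate
11 | (2S)-2-ethyl-4-oxohexanal 4-O-oxide (carbonyl oxide) | O=C[C@@H](CC)CC(CC)=[O+][O-] | intermediate
12 | (2S)-2-ethyl-4-hydroperoxy-4-methoxyhexanal | O=C[C@@H](CC)CC(CC)(OC)OO | intermediate
13 | (4S)-4,6-diethyl-6-methoxy-1,2-dioxan-3-ol (epimer mixture at C3 and C6) | CC[C@H]1CC(CC)(OC)OOC1O | intermediate
14 | (4S)-4,6-diethyl-3,6-dimethoxy-1,2-dioxane (epimer mixture at C3 and C6) | CC[C@H]1CC(CC)(OC)OOC1OC | intermediate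
15 | (E)-pent-2-enal | CC/C=C/C=O | starting material
16 | (R,E)-hept-4-en-3-ol | CC[C@@H](O)/C=C/CC | intermediate
17 | (R,E)-3-[(1-ethoxyethenyl)oxy]hept-4-ene | C=C(OCC)O[C@H](CC)/C=C/CC | intermediate
18 | ethyl (R,E)-3-ethylhept-4-enoate | CCOC(=O)C[C@@H](CC)/C=C/CC | intermediate
19 | (R,E)-3-ethylhept-4-enal | O=CC[C@@H](CC)/C=C/CC | intermediate
20 | (R,E)-4-ethyloct-5-en-1-yne | C#CC[C@@H](CC)/C=C/CC | intermediate
21 | [(1E,4R,5E)-2,4-diethylocta-1,5-dien-1-yl]copper (MgBr2 complex) | [Cu]/C=C(CC)/C[C@@H](CC)/C=C/CC | intermediate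
22 | (1E,4R,5E)-2,4-diethyl-1-iodoocta-1,5-diene | I/C=C(CC)/C[C@@H](CC)/C=C/CC | intermediate
23 | [(1E,4R,5E)-2,4-diethylocta-1,5-dien-1-yl]lithium | [Li]/C=C(CC)/C[C@@H](CC)/C=C/CC | intermediate
24 | [(1E,4R,5E)-2,4-diethylocta-1,5-dien-1-yl]trimethylsilane | C[Si](C)(C)/C=C(CC)/C[C@@H](CC)/C=C/CC | intermediate
25 | (4S)-4,6-diethyl-3-methoxy-1,2-dioxan-6-ylium (C6 peroxycarbenium ion) | CC[C@H]1CC(CC)=[O+]OC1OC | intermediate
26 | β-silyl cation: C6 adduct of 25 and 24, cation at C8, SiMe3 at C7 | CC/C=C/[C@H](CC)C[C+](CC)C([Si](C)(C)C)[C@@]1(CC)C[C@H](CC)C(OC)OO1 | intermediate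
27 | (4S,6R)-4,6-diethyl-6-[(1E,4R,5E)-2,4-diethylocta-1,5-dien-1-yl]-3-methoxy-1,2-dioxane (C3 epimers) | CC/C=C/[C@H](CC)C/C(=C/[C@@]1(CC)C[C@H](CC)C(OC)OO1)CC | intermediate
28 | (4S,6R)-4,6-diethyl-6-[(1E,4R,5E)-2,4-diethylocta-1,5-dien-1-yl]-1,2-dioxan-3-ylium (C3 peroxycarbenium ion) | CC/C=C/[C@H](CC)C/C(=C/[C@@]1(CC)C[C@H](CC)C=[O+]O1)CC | intermediate
29 | methyl 2-[(3S,4S,6R)-4,6-diethyl-6-[(1E,4R,5E)-2,4-diethylocta-1,5-dien-1-yl]-1,2-dioxan-3-yl]acetate | CC/C=C/[C@H](CC)C/C(=C/[C@@]1(CC)C[C@H](CC)[C@H](CC(=O)OC)OO1)CC | intermediate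
30 | plakortide N, 2-[(3S,4S,6R)-4,6-diethyl-6-[(1E,4R,5E)-2,4-diethylocta-1,5-dien-1-yl]-1,2-dioxan-3-yl]acetic acid | CC/C=C/[C@H](CC)C/C(=C/[C@@]1(CC)C[C@H](CC)[C@H](CC(=O)O)OO1)CC | target

**Step count**
Total: 14 steps. Longest linear sequence: 9 steps (steps 1–6, then 12–14).

**Steps most likely to fail**

1. Step 12 (proposed new method). The vinylsilane may be too weak a π-nucleophile, so that the tertiary peroxycarbenium ion loses a proton or suffers O–O heterolysis before C–C bond formation, and the acid may re-ionise the tertiary allylic peroxide once formed. The fallback makes the C6–C7 bond before the peroxide, using known chemistry only; it sets out from cyclobutene 9 and vinyl iodide 22 and comes back at 27. Ozonolysis of 9 in CH2Cl2 with PPh3 work-up should give (S)-2-ethyl-4-oxohexanal F1, whose aldehyde is acetalised selectively (HC(OMe)3, MeOH, cat. PPTS) to (S)-5-ethyl-6,6-dimethoxyhexan-3-one F2. The alkenyllithium from 22 (t-BuLi, then CeCl3, −78 °C) adds to the ketone to give (2S,5E,8R,9E)-2,4,6,8-tetraethyl-1,1-dimethoxydodeca-5,9-dien-4-ol F3 as both C4 epimers. Acid-catalysed perhydrolysis (ethereal H2O2, cat. TsOH, 0 °C) gives the tertiary allylic hydroperoxide (2S,5E,8R,9E)-2,4,6,8-tetraethyl-4-hydroperoxy-1,1-dimethoxydodeca-5,9-diene F4, which closes on the acetal carbon with loss of methanol to 27 and its C6 epimer, separated by chromatography. Only the hydroperoxide at the ring-forming allyl terminus can close to a six-membered ring, which should drain the allylic isomer through the reversible ionisation. In this fallback the ring is made by hydroperoxide–acetal cyclisation and C6 is not controlled.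

2. Step 13. The Lewis acid may ionise the tertiary allylic C6–O bond or cleave the ring C3–O bond in competition with exocyclic loss of methoxide, and facial selectivity may erode if the cation reacts through a twist conformer. The fallback avoids Lewis acid; it sets out from 27 and comes back at 29. Mild acetal hydrolysis (AcOH/THF/H2O) should give (4S,6R)-4,6-diethyl-6-[(1E,4R,5E)-2,4-diethylocta-1,5-dien-1-yl]-1,2-dioxan-3-ol F5, which is in equilibrium with its open hydroperoxy aldehyde. Wittig olefination with methyl (triphenylphosphoranylidene)acetate gives methyl (2E,4S,6R,7E,10R,11E)-4,6,8,10-tetraethyl-6-hydroperoxytetradeca-2,7,11-trienoate F6, and base-mediated 6-exo peroxy-Michael addition (Et2NH, CF3CH2OH) closes it to 29 together with its C3 epimer, which is separated. Stereocontrol at C3 is weaker in this variant.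

3. Step 6. Intramolecular recombination of the carbonyl oxide with the tethered aldehyde or oligomeric peroxide formation may outrun methanol capture, the acid-catalysed exchange may strip hydrogen peroxide from the ring, and the volatile alkene may be lost in the gas stream. The fallback keeps a four-to-six ring expansion but uses the radical aerobic variant; it sets out from 9 and comes back at 14. Dihydroxylation (cat. OsO4, NMO) gives (3S)-1,3-diethylcyclobutane-1,2-diol F7 and selective O-methylation of the secondary hydroxyl (NaH, MeI) gives (3S)-1,3-diethyl-2-methoxycyclobutan-1-ol F8. The cobalt-catalysed aerobic oxidative ring expansion of cyclobutanols (Co(acac)2, O2, rt; β-scission towards the α-methoxy carbon, O2 capture, closure on the ketone) should give (4S)-4,6-diethyl-3-methoxy-1,2-dioxan-6-ol F9, and ketalisation (HC(OMe)3, cat. PPTS) converts it into 14.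

**Further compounds**
F1 | step 12 | (S)-2-ethyl-4-oxohexanal | CCC(=O)C[C@H](CC)C=O
F2 | step 12 | (S)-5-ethyl-6,6-dimethoxyhexan-3-one | CCC(=O)C[C@H](CC)C(OC)OC
F3 | step 12 | (2S,5E,8R,9E)-2,4,6,8-tetraethyl-1,1-dimethoxydodeca-5,9-dien-4-ol (C4 epimers) | CC/C=C/[C@H](CC)C/C(=C/C(O)(CC)C[C@H](CC)C(OC)OC)CC
F4 | step 12 | (2S,5E,8R,9E)-2,4,6,8-tetraethyl-4-hydroperoxy-1,1-dimethoxydodeca-5,9-diene (C4 epimers) | CC/C=C/[C@H](CC)C/C(=C/C(OO)(CC)C[C@H](CC)C(OC)OC)CC
F5 | step 13 | (4S,6R)-4,6-diethyl-6-[(1E,4R,5E)-2,4-diethylocta-1,5-dien-1-yl]-1,2-dioxan-3-ol | CC/C=C/[C@H](CC)C/C(=C/[C@@]1(CC)C[C@H](CC)C(O)OO1)CC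
F6 | step 13 | methyl (2E,4S,6R,7E,10R,11E)-4,6,8,10-tetraethyl-6-hydroperoxytetradeca-2,7,11-trienoate | CC/C=C/[C@H](CC)C/C(=C/[C@](CC)(OO)C[C@H](CC)/C=C/C(=O)OC)CC
F7 | step 6 | (3S)-1,3-diethylcyclobutane-1,2-diol (cis-diol) | CC[C@H]1CC(O)(CC)C1O
F8 | step 6 | (3S)-1,3-diethyl-2-methoxycyclobutan-1-ol | CC[C@H]1CC(O)(CC)C1OC
F9 | step 6 | (4S)-4,6-diethyl-3-methoxy-1,2-dioxan-6-ol | CC[C@H]1CC(CC)(O)OOC1OC
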